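**Retrosynthetic overview**

1. Numbering used throughout: C1 = ring-fusion carbon bearing CH3, C2 and C3 = cyclopentane CH2, C4 = C(OH)(i-Pr), C5 = ring-fusion CH, C6 = CH–O–vanilloyl, C7 = CH2, C8 = C(OH)CH3, C9=C10 = ring alkene. The plan rests on the cyclopentane C1–C2–C3–C4–C5: its C3–C4–C5 part bridges the C1–C2 bond and C4 bears one oxygen and one carbon branch, so C4 can enter as the central carbon of a trimethylenemethane unit whose exocyclic CH2 stands for the later ketone.
2. Late stage: vanillate at O6 last; C4 carbinol from a C4 ketone (cleavage of C4=CH2, isopropyl addition); C9=C10 from a C10 ketone through its enol triflate. This leads back to a trans-fused bicyclic C10 ketone with C4=CH2.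
3. Key disconnection: C2–C3 and C1–C5, by an intramolecular palladium–trimethylenemethane (3+2) cycloaddition of an acyclic isopropenyl ketone that carries a 2-(trimethylsilylmethyl)allyl acetate at C5. The cyclopentane and the seven-membered ring close together in this step (C2–C3 first, then the shared bond C1–C5); no ring exists before it.
4. Acyclic chain: C4–C5 by addition of 2-lithio-3-(trimethylsilyl)propene to a C5 aldehyde; C10–C1 by isopropenyl Grignard addition and oxidation. The enone is made last so that no organolithium meets it.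
5. Chain stereocentres: C6 from (S)-benzyl glycidyl ether; C8 by Sharpless epoxidation of an (E)-allylic alcohol (from alkyne carboalumination) and hydride opening of the epoxide.

Key step: step 13

Remark: the C5 acetate (15–18) and the C10 carbinol (17) are carried as epimer mixtures, since C5 is erased on ionisation and C10 on oxidation. Locants in the names of bicyclic compounds follow the numbering of line 1, not von Baeyer numbering.

**Route**

Step 1
Reactants: 1 (S)-benzyl glycidyl ether
Product: 2 (2S)-1-(benzyloxy)pent-4-yn-2-ol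
Conditions: LiC≡CH·H2NCH2CH2NH2, DMSO, rt
Reagents that add atoms: lithium acetylide–ethylenediamine complex, [Li+].[C-]#C.NCCN
Why: SN2 opening of the terminal epoxide by acetylide at the unsubstituted CH2 carbon, so that the existing carbinol centre (C6, S) is carried over untouched.

Step 2
Reactants: 2 (2S)-1-(benzyloxy)pent-4-yn-2-ol
Product: 3 (2S)-1-(benzyloxy)-2-(tert-butyldimethylsilyloxy)pent-4-yne
Conditions: TBSCl, imidazole, DMF, rt
Reagents that add atoms: tert-butyldimethylsilyl chloride, CC(C)(C)[Si](C)(C)Cl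
Why: Imidazole-promoted silylation of the secondary alcohol gives the C6 silyl ether that has to last until step 18.

Step 3
Reactants: 3 (2S)-1-(benzyloxy)-2-(tert-butyldimethylsilyloxy)pent-4-yne
Product: 6 (2E,5S)-6-(benzyloxy)-5-(tert-butyldimethylsilyloxy)-3-methylhex-2-en-1-ol, via alkenyldimethylalane 4 (not isolated), via lithium alkenyl(butyl)dimethylaluminate 5 (not isolated)
Conditions: Me3Al, Cp2ZrCl2 (25 mol%), ClCH2CH2Cl, rt; n-BuLi, −78 °C; (CH2O)n, THF, rt
Reagents that add atoms: trimethylaluminium, C[Al](C)C; formaldehyde (from paraformaldehyde), C=O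
Why: Zirconium-catalysed (Negishi) carboalumination adds CH3 and aluminium syn across the terminal alkyne with methyl on the internal carbon, which fixes the E geometry of the C8=C9 bond, and the derived aluminate is hydroxymethylated by formaldehyde with retention of that geometry.

Step 4
Reactants: 6 (2E,5S)-6-(benzyloxy)-5-(tert-butyldimethylsilyloxy)-3-methylhex-2-en-1-ol
Product: 7 [(2S,3S)-3-[(2S)-3-(benzyloxy)-2-(tert-butyldimethylsilyloxy)propyl]-3-methyloxiran-2-yl]methanol
Conditions: Ti(OiPr)4, L-(+)-diethyl tartrate, t-BuOOH, 4 Å MS, CH2Cl2, −20 °C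
Reagents that add atoms: tert-butyl hydroperoxide, CC(C)(C)OO
Why: Sharpless asymmetric epoxidation is reagent-controlled, and with L-(+)-diethyl tartrate an (E)-3-methylalk-2-en-1-ol is expected to give the (2S,3S)-epoxide, which sets C8 (and for the moment C9) irrespective of the remote C6 centre.

Step 5
Reactants: 7 [(2S,3S)-3-[(2S)-3-(benzyloxy)-2-(tert-butyldimethylsilyloxy)propyl]-3-methyloxiran-2-yl]methanol
Product: 8 (3R,5S)-6-(benzyloxy)-5-(tert-butyldimethylsilyloxy)-3-methylhexane-1,3-diol
Conditions: NaAlH2(OCH2CH2OMe)2, THF, 0 °C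
Reagents that add atoms: none
Why: Alkoxyaluminate-directed hydride delivery opens the 2,3-epoxy alcohol at C9 to the 1,3-diol, and since the C8–O bond is not broken the C8 configuration is kept (the descriptor changes only through priorities).

Step 6
Reactants: 8 (3R,5S)-6-(benzyloxy)-5-(tert-butyldimethylsilyloxy)-3-methylhexane-1,3-diol
Product: 9 (2S,4R)-1-(benzyloxy)-2-(tert-butyldimethylsilyloxy)-4-methyl-4,6-bis(triethylsilyloxy)hexane
Conditions: Et3SiOTf (2.5 equiv), 2,6-lutidine, CH2Cl2, −78 → 0 °C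
Reagents that add atoms: triethylsilyl trifluoromethanesulfonate, CC[Si](CC)(CC)OS(=O)(=O)C(F)(F)F
Why: The silyl triflate with a hindered pyridine base silylates both the primary and the tertiary hydroxyl, the tertiary TES ether being the C8 protecting group and the primary one a latent aldehyde.

Step 7
Reactants: 9 (2S,4R)-1-(benzyloxy)-2-(tert-butyldimethylsilyloxy)-4-methyl-4,6-bis(triethylsilyloxy)hexane
Product: 10 (2S,4R)-2-(tert-butyldimethylsilyloxy)-4-methyl-4,6-bis(triethylsilyloxy)hexan-1-ol
Conditions: H2 (1 atm), Pd/C, EtOAc, rt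
Reagents that add atoms: none
Why: Catalytic hydrogenolysis cleaves the benzyl ether; the molecule has no C=C bond at this stage and the silyl ethers should be stable in a non-protic solvent.

Step 8
Reactants: 10 (2S,4R)-2-(tert-butyldimethylsilyloxy)-4-methyl-4,6-bis(triethylsilyloxy)hexan-1-ol
Product: 11 (2S,4R)-2-(tert-butyldimethylsilyloxy)-4-methyl-4,6-bis(triethylsilyloxy)hexanal
Conditions: Dess–Martin periodinane, NaHCO3, CH2Cl2, 0 °C → rt
Reagents that add atoms: none
Why: Dess–Martin oxidation under buffered conditions should give the α-silyloxy aldehyde without epimerisation at C6.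

Step 9
Reactants: 11 (2S,4R)-2-(tert-butyldimethylsilyloxy)-4-methyl-4,6-bis(triethylsilyloxy)hexanal; 12 2-bromo-3-(trimethylsilyl)propene
Product: 15 (4S,6R)-4-(tert-butyldimethylsilyloxy)-6-methyl-6,8-bis(triethylsilyloxy)-2-[(trimethylsilyl)methyl]oct-1-en-3-yl acetate (C3 epimers; C3 = C5 of the target), via 2-lithio-3-(trimethylsilyl)propene 13 (not isolated), via lithium alkoxide 14 (not isolated)
Conditions: 12, t-BuLi (2 equiv), Et2O, −78 °C; 11; Ac2O, −78 → 0 °C
Reagents that add atoms: acetic anhydride, CC(=O)OC(C)=O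
Why: Bromine–lithium exchange gives the vinyllithium, which adds 1,2 to the only electrophile present, and acetylation of the lithium alkoxide at low temperature forestalls silyl migration from O6; C5 is left as an epimer mixture because both epimers ionise to the same allyl complex in step 13.

Step 10
Reactants: 15 (4S,6R)-4-(tert-butyldimethylsilyloxy)-6-methyl-6,8-bis(triethylsilyloxy)-2-[(trimethylsilyl)methyl]oct-1-en-3-yl acetate
Product: 16 (4S,6S)-4-(tert-butyldimethylsilyloxy)-6-methyl-8-oxo-6-(triethylsilyloxy)-2-[(trimethylsilyl)methyl]oct-1-en-3-yl acetate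
Conditions: (COCl)2, DMSO, CH2Cl2, −78 → −30 °C; Et3N
Reagents that add atoms: none
Why: Under Swern conditions a primary triethylsilyl ether is cleaved and oxidised in one operation to the aldehyde, while the tertiary TES ether, the secondary TBS ether, the acetate and the allylsilane should be left.

Step 11
Reactants: 16 (4S,6S)-4-(tert-butyldimethylsilyloxy)-6-methyl-8-oxo-6-(triethylsilyloxy)-2-[(trimethylsilyl)methyl]oct-1-en-3-yl acetate
Product: 17 (4S,6R)-4-(tert-butyldimethylsilyloxy)-8-hydroxy-6,9-dimethyl-6-(triethylsilyloxy)-2-[(trimethylsilyl)methyl]deca-1,9-dien-3-yl acetate (C3 and C8 epimers)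
Conditions: CH2=C(CH3)MgBr (1.2 equiv), THF, −78 °C
Reagents that add atoms: isopropenylmagnesium bromide, CC(=C)[Mg]Br
Why: Grignard 1,2-addition to the aldehyde, which at −78 °C should be much faster than attack on the hindered secondary acetate; the new C10 centre is erased in step 12.

Step 12
Reactants: 17 (4S,6R)-4-(tert-butyldimethylsilyloxy)-8-hydroxy-6,9-dimethyl-6-(triethylsilyloxy)-2-[(trimethylsilyl)methyl]deca-1,9-dien-3-yl acetate
Product: 18 (4S,6S)-4-(tert-butyldimethylsilyloxy)-6,9-dimethyl-8-oxo-6-(triethylsilyloxy)-2-[(trimethylsilyl)methyl]deca-1,9-dien-3-yl acetate (C3 epimers)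
Conditions: Dess–Martin periodinane, NaHCO3, CH2Cl2, rt
Reagents that add atoms: none
Why: Dess–Martin oxidation of the allylic alcohol gives the isopropenyl ketone under neutral conditions that should spare the allylsilane, the allylic acetate and the β-silyloxy ketone.

Step 13
Reactants: 18 (4S,6S)-4-(tert-butyldimethylsilyloxy)-6,9-dimethyl-8-oxo-6-(triethylsilyloxy)-2-[(trimethylsilyl)methyl]deca-1,9-dien-3-yl acetate
Product: 19 (1S,5S,6S,8S)-6-(tert-butyldimethylsilyloxy)-1,8-dimethyl-4-methylidene-8-(triethylsilyloxy)bicyclo[5.3.0]decan-10-one (trans-fused)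
Conditions: Pd(OAc)2 (10 mol%), P(OiPr)3 (60 mol%), THF (0.01 M), reflux
Reagents that add atoms: none
Why: Zerovalent palladium, formed from Pd(OAc)2 and the phosphite, ionises the allylic acetate and the acetate then takes the silyl group, so that a palladium–trimethylenemethane zwitterion arises with its negative end on C3 (the carbon that carried silicon); C3 should add to the unsubstituted β-carbon C2 of the isopropenyl ketone, and the C1 enolate then alkylates the allyl terminus C5 on the face away from palladium, which makes C1 quaternary. The closest known reaction type is the intramolecular palladium–trimethylenemethane (3+2) cycloaddition of 2-(silylmethyl)allyl esters tethered to enones, enoates or vinyl sulfones, which gives bicyclo[3.3.0], [4.3.0] and [5.3.0] skeletons, together with the intermolecular addition of the same dipole to α-substituted acceptors, which creates quaternary carbons; what goes beyond these cases is that the tether here enters through the ketone carbonyl, so the tether-bearing terminus must bond to the α-carbon. As to ring closure, the C2–C3 bond is made first with the chain folded as in the product (formally a ten-membered ring), and the C1–C5 bond then closes the cyclopentane by exo attack on the allyl terminus (C4=CH2 stays exocyclic) and with it, through the tether, the seven-membered ring. C1 and C5 are both set in this second bond formation: a chair-like fold of the C5–C10 chain with the bulky C6 silyloxy group pseudo-equatorial should expose the enolate face that places the C1 methyl anti to the C6 oxygen, and attack anti to palladium on the syn-configured allyl unit should put C5–H trans to that methyl (trans ring fusion). The selectivities needed are the fused over the bridged mode (C5 to C2) and closure at C5 instead of the unsubstituted terminus; the site of the charge in the first-formed dipole, a seven- instead of an eight-membered fold and the strain of the nine-membered bridged alternative should secure them, and high dilution holds back intermolecular addition.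

Step 14
Reactants: 19 (1S,5S,6S,8S)-6-(tert-butyldimethylsilyloxy)-1,8-dimethyl-4-methylidene-8-(triethylsilyloxy)bicyclo[5.3.0]decan-10-one
Product: 20 (1S,5S,6S,8S)-6-(tert-butyldimethylsilyloxy)-1,8-dimethyl-4-methylidene-8-(triethylsilyloxy)bicyclo[5.3.0]dec-9-en-10-yl trifluoromethanesulfonate
Conditions: KN(SiMe3)2, PhNTf2, THF, −78 °C
Reagents that add atoms: N-phenylbis(trifluoromethanesulfonimide), O=S(=O)(N(c1ccccc1)S(=O)(=O)C(F)(F)F)C(F)(F)F
Why: Deprotonation can occur only at C9 because C1 is quaternary, and O-sulfonylation of the enolate by the triflimide present in the flask should give the C9=C10 enol triflate before the β-silyloxy group at C8 can be eliminated.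

Step 15
Reactants: 20 (1S,5S,6S,8S)-6-(tert-butyldimethylsilyloxy)-1,8-dimethyl-4-methylidene-8-(triethylsilyloxy)bicyclo[5.3.0]dec-9-en-10-yl trifluoromethanesulfonate
Product: 21 (1R,5S,6S,8S)-6-(tert-butyldimethylsilyloxy)-1,8-dimethyl-4-methylidene-8-(triethylsilyloxy)bicyclo[5.3.0]dec-9-ene
Conditions: Pd(OAc)2 (5 mol%), PPh3, Et3N, HCO2H, DMF, 60 °C
Reagents that add atoms: none
Why: Palladium-catalysed formate reduction of the enol triflate (oxidative addition, formate-to-hydride exchange, reductive elimination) replaces OTf by H and gives the C9=C10 alkene without a cationic intermediate that could rearrange at the neopentyl C10 position.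

Step 16
Reactants: 21 (1R,5S,6S,8S)-6-(tert-butyldimethylsilyloxy)-1,8-dimethyl-4-methylidene-8-(triethylsilyloxy)bicyclo[5.3.0]dec-9-ene
Product: 23 (1R,5S,6S,8S)-6-(tert-butyldimethylsilyloxy)-1,8-dimethyl-8-(triethylsilyloxy)bicyclo[5.3.0]dec-9-en-4-one, via vicinal diol 22 (not isolated)
Conditions: OsO4 (2 mol%), N-methylmorpholine N-oxide, acetone/H2O, 0 °C; NaIO4, THF/H2O, rt
Reagents that add atoms: N-methylmorpholine N-oxide, C[N+]1([O-])CCOCC1; water, O (both enter through catalytic OsO4)
Why: Osmium tetroxide dihydroxylation should take the accessible exocyclic 1,1-disubstituted alkene and not the ring alkene, which lies between the quaternary C1 and C8, and periodate cleavage of the diol then gives the cyclopentanone (the C4 centre of the diol is lost again).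

Step 17
Reactants: 23 (1R,5S,6S,8S)-6-(tert-butyldimethylsilyloxy)-1,8-dimethyl-8-(triethylsilyloxy)bicyclo[5.3.0]dec-9-en-4-one
Product: 24 (1R,4R,5S,6S,8S)-6-(tert-butyldimethylsilyloxy)-1,8-dimethyl-4-(propan-2-yl)-8-(triethylsilyloxy)bicyclo[5.3.0]dec-9-en-4-ol
Conditions: i-PrMgCl, CeCl3, THF, −78 → 0 °C
Reagents that add atoms: isopropylmagnesium chloride, CC(C)[Mg]Cl
Why: Organocerium 1,2-addition suppresses enolisation of the hindered cyclopentanone, and the angular C1 methyl shields the β-face so that isopropyl should enter from the α-face (the side of C5–H), which gives the 4R carbinol with its hydroxyl cis to the C1 methyl.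

Step 18
Reactants: 24 (1R,4R,5S,6S,8S)-6-(tert-butyldimethylsilyloxy)-1,8-dimethyl-4-(propan-2-yl)-8-(triethylsilyloxy)bicyclo[5.3.0]dec-9-en-4-ol
Product: 25 (1R,4R,5S,6S,8S)-1,8-dimethyl-4-(propan-2-yl)bicyclo[5.3.0]dec-9-ene-4,6,8-triol
Conditions: Bu4NF, THF, rt → 40 °C
Reagents that add atoms: none
Why: Fluoride-induced desilylation removes the secondary TBS ether and the tertiary TES ether to give the triol.

Step 19
Reactants: 26 vanillic acid
Product: 27 4-acetoxy-3-methoxybenzoic acid
Conditions: Ac2O, NaOH, H2O, 0 °C; HCl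
Reagents that add atoms: acetic anhydride, CC(=O)OC(C)=O
Why: Schotten–Baumann acetylation of the phenoxide in water masks the phenol, the only competing nucleophile of vanillic acid, while the carboxylate is not acylated durably under these conditions.

Step 20
Reactants: 25 (1R,4R,5S,6S,8S)-1,8-dimethyl-4-(propan-2-yl)bicyclo[5.3.0]dec-9-ene-4,6,8-triol; 27 4-acetoxy-3-methoxybenzoic acid
Product: 28 (1R,4R,5S,6S,8S)-4,8-dihydroxy-1,8-dimethyl-4-(propan-2-yl)bicyclo[5.3.0]dec-9-en-6-yl 4-acetoxy-3-methoxybenzoate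
Conditions: DCC, DMAP (cat.), CH2Cl2, rt
Reagents that add atoms: none
Why: Steglich esterification should acylate the only secondary hydroxyl (C6), the tertiary hydroxyls at C4 and C8 being too hindered, and since the C6–O bond is not broken the configuration is kept.

Step 21
Reactants: 28 (1R,4R,5S,6S,8S)-4,8-dihydroxy-1,8-dimethyl-4-(propan-2-yl)bicyclo[5.3.0]dec-9-en-6-yl 4-acetoxy-3-methoxybenzoate
Product: 29 (1R,4R,5S,6S,8S)-4,8-dihydroxy-1,8-dimethyl-4-(propan-2-yl)bicyclo[5.3.0]dec-9-en-6-yl 4-hydroxy-3-methoxybenzoate (CNP0243386.2)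
Conditions: pyrrolidine, CH2Cl2, 0 °C → rt
Reagents that add atoms: none
Why: Aminolysis by pyrrolidine should cleave the activated aryl acetate much faster than the hindered secondary vanillate ester and so release the phenol.

**Compound list**

1 | (S)-benzyl glycidyl ether | C1O[C@@H]1COCc1ccccc1 | starting material
2 | (2S)-1-(benzyloxy)pent-4-yn-2-ol | C#CC[C@H](O)COCc1ccccc1 | intermediate
3 | (2S)-1-(benzyloxy)-2-(tert-butyldimethylsilyloxy)pent-4-yne | C#CC[C@H](O[Si](C)(C)C(C)(C)C)COCc1ccccc1 | intermediate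
4 | [(1E,4S)-5-(benzyloxy)-4-(tert-butyldimethylsilyloxy)-2-methylpent-1-en-1-yl]dimethylalane | C[Al](C)/C=C(\C)C[C@H](O[Si](C)(C)C(C)(C)C)COCc1ccccc1 | intermediate (not isolated)
5 | lithium butyl[(1E,4S)-5-(benzyloxy)-4-(tert-butyldimethylsilyloxy)-2-methylpent-1-en-1-yl]dimethylaluminate | [Li+].CCCC[Al-](C)(C)/C=C(\C)C[C@H](O[Si](C)(C)C(C)(C)C)COCc1ccccc1 | intermediate (not isolated)
6 | (2E,5S)-6-(benzyloxy)-5-(tert-butyldimethylsilyloxy)-3-methylhex-2-en-1-ol | OC/C=C(\C)C[C@H](O[Si](C)(C)C(C)(C)C)COCc1ccccc1 | intermediate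
7 | [(2S,3S)-3-[(2S)-3-(benzyloxy)-2-(tert-butyldimethylsilyloxy)propyl]-3-methyloxiran-2-yl]methanol | OC[C@@H]1O[C@@]1(C)C[C@H](O[Si](C)(C)C(C)(C)C)COCc1ccccc1 | intermediate
8 | (3R,5S)-6-(benzyloxy)-5-(tert-butyldimethylsilyloxy)-3-methylhexane-1,3-diol | OCC[C@@](C)(O)C[C@H](O[Si](C)(C)C(C)(C)C)COCc1ccccc1 | intermediate
9 | (2S,4R)-1-(benzyloxy)-2-(tert-butyldimethylsilyloxy)-4-methyl-4,6-bis(triethylsilyloxy)hexane | CC[Si](CC)(CC)OCC[C@@](C)(O[Si](CC)(CC)CC)C[C@H](O[Si](C)(C)C(C)(C)C)COCc1ccccc1 | intermediate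
10 | (2S,4R)-2-(tert-butyldimethylsilyloxy)-4-methyl-4,6-bis(triethylsilyloxy)hexan-1-ol | CC[Si](CC)(CC)OCC[C@@](C)(O[Si](CC)(CC)CC)C[C@H](O[Si](C)(C)C(C)(C)C)CO | intermediate
11 | (2S,4R)-2-(tert-butyldimethylsilyloxy)-4-methyl-4,6-bis(triethylsilyloxy)hexanal | CC[Si](CC)(CC)OCC[C@@](C)(O[Si](CC)(CC)CC)C[C@H](O[Si](C)(C)C(C)(C)C)C=O | intermediate
12 | 2-bromo-3-(trimethylsilyl)propene | C=C(Br)C[Si](C)(C)C | starting material
13 | 2-lithio-3-(trimethylsilyl)propene | [Li]C(=C)C[Si](C)(C)C | intermediate (not isolated)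
14 | lithium (4S,6R)-4-(tert-butyldimethylsilyloxy)-6-methyl-6,8-bis(triethylsilyloxy)-2-[(trimethylsilyl)methyl]oct-1-en-3-olate (C3 epimers) | CC[Si](CC)(CC)OCC[C@@](C)(O[Si](CC)(CC)CC)C[C@H](O[Si](C)(C)C(C)(C)C)C([O-])C(=C)C[Si](C)(C)C.[Li+] | intermediate (not isolated)
15 | (4S,6R)-4-(tert-butyldimethylsilyloxy)-6-methyl-6,8-bis(triethylsilyloxy)-2-[(trimethylsilyl)methyl]oct-1-en-3-yl acetate (C3 epimers) | CC[Si](CC)(CC)OCC[C@@](C)(O[Si](CC)(CC)CC)C[C@H](O[Si](C)(C)C(C)(C)C)C(OC(C)=O)C(=C)C[Si](C)(C)C | intermediate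
16 | (4S,6S)-4-(tert-butyldimethylsilyloxy)-6-methyl-8-oxo-6-(triethylsilyloxy)-2-[(trimethylsilyl)methyl]oct-1-en-3-yl acetate (C3 epimers) | O=CC[C@@](C)(O[Si](CC)(CC)CC)C[C@H](O[Si](C)(C)C(C)(C)C)C(OC(C)=O)C(=C)C[Si](C)(C)C | intermediate
17 | (4S,6R)-4-(tert-butyldimethylsilyloxy)-8-hydroxy-6,9-dimethyl-6-(triethylsilyloxy)-2-[(trimethylsilyl)methyl]deca-1,9-dien-3-yl acetate (C3 and C8 epimers) | C=C(C)C(O)C[C@@](C)(O[Si](CC)(CC)CC)C[C@H](O[Si](C)(C)C(C)(C)C)C(OC(C)=O)C(=C)C[Si](C)(C)C | intermediate
18 | (4S,6S)-4-(tert-butyldimethylsilyloxy)-6,9-dimethyl-8-oxo-6-(triethylsilyloxy)-2-[(trimethylsilyl)methyl]deca-1,9-dien-3-yl acetate (C3 epimers; key-step precursor) | C=C(C)C(=O)C[C@@](C)(O[Si](CC)(CC)CC)C[C@H](O[Si](C)(C)C(C)(C)C)C(OC(C)=O)C(=C)C[Si](C)(C)C | intermediate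
19 | (1S,5S,6S,8S)-6-(tert-butyldimethylsilyloxy)-1,8-dimethyl-4-methylidene-8-(triethylsilyloxy)bicyclo[5.3.0]decan-10-one (trans-fused; key-step product) | CC(C)(C)[Si](C)(C)O[C@H]2C[C@](C)(O[Si](CC)(CC)CC)CC(=O)[C@@]3(C)CCC(=C)[C@H]23 | intermediate
20 | (1S,5S,6S,8S)-6-(tert-butyldimethylsilyloxy)-1,8-dimethyl-4-methylidene-8-(triethylsilyloxy)bicyclo[5.3.0]dec-9-en-10-yl trifluoromethanesulfonate | CC(C)(C)[Si](C)(C)O[C@H]2C[C@](C)(O[Si](CC)(CC)CC)C=C(OS(=O)(=O)C(F)(F)F)[C@@]3(C)CCC(=C)[C@H]23 | intermediate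
21 | (1R,5S,6S,8S)-6-(tert-butyldimethylsilyloxy)-1,8-dimethyl-4-methylidene-8-(triethylsilyloxy)bicyclo[5.3.0]dec-9-ene | CC(C)(C)[Si](C)(C)O[C@H]2C[C@](C)(O[Si](CC)(CC)CC)C=C[C@@]3(C)CCC(=C)[C@H]23 | intermediate
22 | (1R,5S,6S,8S)-6-(tert-butyldimethylsilyloxy)-4-(hydroxymethyl)-1,8-dimethyl-8-(triethylsilyloxy)bicyclo[5.3.0]dec-9-en-4-ol (C4 epimers) | CC(C)(C)[Si](C)(C)O[C@H]2C[C@](C)(O[Si](CC)(CC)CC)C=C[C@@]3(C)CCC(O)(CO)[C@H]23 | intermediate (not isolated)
23 | (1R,5S,6S,8S)-6-(tert-butyldimethylsilyloxy)-1,8-dimethyl-8-(triethylsilyloxy)bicyclo[5.3.0]dec-9-en-4-one | CC(C)(C)[Si](C)(C)O[C@H]2C[C@](C)(O[Si](CC)(CC)CC)C=C[C@@]3(C)CCC(=O)[C@H]23 | intermediate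
24 | (1R,4R,5S,6S,8S)-6-(tert-butyldimethylsilyloxy)-1,8-dimethyl-4-(propan-2-yl)-8-(triethylsilyloxy)bicyclo[5.3.0]dec-9-en-4-ol | CC(C)(C)[Si](C)(C)O[C@H]2C[C@](C)(O[Si](CC)(CC)CC)C=C[C@@]3(C)CC[C@@](O)(C(C)C)[C@H]23 | intermediate
25 | (1R,4R,5S,6S,8S)-1,8-dimethyl-4-(propan-2-yl)bicyclo[5.3.0]dec-9-ene-4,6,8-triol | O[C@H]2C[C@](C)(O)C=C[C@@]3(C)CC[C@@](O)(C(C)C)[C@H]23 | intermediate
26 | vanillic acid | COc1cc(C(=O)O)ccc1O | starting material
27 | 4-acetoxy-3-methoxybenzoic acid | COc1cc(C(=O)O)ccc1OC(C)=O | intermediate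
28 | (1R,4R,5S,6S,8S)-4,8-dihydroxy-1,8-dimethyl-4-(propan-2-yl)bicyclo[5.3.0]dec-9-en-6-yl 4-acetoxy-3-methoxybenzoate | COc1cc(C(=O)O[C@H]2C[C@](C)(O)C=C[C@@]3(C)CC[C@@](O)(C(C)C)[C@H]23)ccc1OC(C)=O | intermediate
29 | (1R,4R,5S,6S,8S)-4,8-dihydroxy-1,8-dimethyl-4-(propan-2-yl)bicyclo[5.3.0]dec-9-en-6-yl 4-hydroxy-3-methoxybenzoate | COc1cc(C(=O)O[C@H]2C[C@](C)(O)C=C[C@@]3(C)CC[C@@](O)(C(C)C)[C@H]23)ccc1O | target

**Step count**

Total step count: 21. Longest linear sequence: 20 steps (1 to 29 through steps 1–18, 20 and 21; step 19 is the side branch).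

**Steps most likely to fail**

Step 13. The dipole may be protonated or add to a second molecule before it reaches the tethered enone. If it does cyclise, the tether-bearing terminus may attack C2 (bridged skeleton), or the enolate may close on the wrong face (cis fusion). The fallback sets out from aldehyde 11 and comes back at 19; it buys the C2–C3 bond with the reagent and makes the other two bonds one at a time. Mono bromine–lithium exchange of 2,5-dibromohexa-1,5-diene (excess, t-BuLi, Et2O, −78 °C) and addition to 11 would give the allylic alcohol F1, which is acetylated (Ac2O, DMAP, pyridine) to the acetate F2. Swern oxidation of the primary TES ether as in step 10 would give the aldehyde F3. An intramolecular Nozaki–Hiyama–Kishi reaction of the vinyl bromide with the aldehyde (CrCl2, NiCl2 cat., DMF, high dilution) would close the ten-membered ring at C1–C10 to the cyclic carbinol F4, and Dess–Martin oxidation would give the cyclic α-methylene ketone F5. Conjugate reduction with LiBH(s-Bu)3 (THF, −78 °C) would create the C1 methyl group and, regiospecifically, the C1 enolate F6. Pd(PPh3)4 would then ionise the C5 acetate so that the enolate closes across the ring on C5 (palladium-catalysed allylation of an enoxyborate) to give 19.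

Step 17. Enolisation of the ketone toward C5 (with loss of the C6 silyloxy group by β-elimination) or hydride transfer from the isopropyl reagent may outrun addition to the hindered carbonyl, and the face selectivity is not secured by precedent. The fallback sets out from 23 and comes back at 24. The 2-propenyl cerium reagent (CH2=C(CH3)MgBr, CeCl3, THF, −78 °C) is smaller, less basic and has no β-hydride to deliver; it would give the isopropenyl carbinol F8. Hydrogenation of its 1,1-disubstituted alkene with H2 and RhCl(PPh3)3 (benzene) should leave the ring alkene between two quaternary carbons and give 24.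

Step 16. Osmylation may not stop at the exocyclic methylene and oxidise the C9=C10 alkene as well, or the exocyclic alkene may already have migrated into the ring under the palladium hydride of step 15. The fallback sets out from 20 and comes back at 23; it cleaves the methylene while C9=C10 is still masked as the electron-poor enol triflate. Ozonolysis of 20 (O3, CH2Cl2/MeOH, −78 °C; Me2S) would give the keto enol triflate F7, and the triflate is then reduced as in step 15 (Pd(OAc)2, PPh3, Et3N, HCO2H, DMF) to 23.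

**Further compounds**

F1 | step 13 | (7S,9R)-2-bromo-7-(tert-butyldimethylsilyloxy)-9-methyl-5-methylidene-9,11-bis(triethylsilyloxy)undec-1-en-6-ol (C6 epimers) | CC[Si](CC)(CC)OCC[C@@](C)(O[Si](CC)(CC)CC)C[C@H](O[Si](C)(C)C(C)(C)C)C(O)C(=C)CCC(Br)=C
F2 | step 13 | (7S,9R)-2-bromo-7-(tert-butyldimethylsilyloxy)-9-methyl-5-methylidene-9,11-bis(triethylsilyloxy)undec-1-en-6-yl acetate | CC[Si](CC)(CC)OCC[C@@](C)(O[Si](CC)(CC)CC)C[C@H](O[Si](C)(C)C(C)(C)C)C(OC(C)=O)C(=C)CCC(Br)=C
F3 | step 13 | (7S,9S)-2-bromo-7-(tert-butyldimethylsilyloxy)-9-methyl-5-methylidene-11-oxo-9-(triethylsilyloxy)undec-1-en-6-yl acetate | O=CC[C@@](C)(O[Si](CC)(CC)CC)C[C@H](O[Si](C)(C)C(C)(C)C)C(OC(C)=O)C(=C)CCC(Br)=C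
F4 | step 13 | ten-membered carbinol: 6-(tert-butyldimethylsilyloxy)-10-hydroxy-8-methyl-1,4-dimethylidene-8-(triethylsilyloxy)cyclodecan-5-yl acetate (target locants; C6 and C8 as in 11; C5 and C10 epimers) | OC1C[C@@](C)(O[Si](CC)(CC)CC)C[C@H](O[Si](C)(C)C(C)(C)C)C(OC(C)=O)C(=C)CCC1=C
F5 | step 13 | ten-membered α-methylene ketone: 6-(tert-butyldimethylsilyloxy)-8-methyl-1,4-dimethylidene-10-oxo-8-(triethylsilyloxy)cyclodecan-5-yl acetate (target locants) | O=C1C[C@@](C)(O[Si](CC)(CC)CC)C[C@H](O[Si](C)(C)C(C)(C)C)C(OC(C)=O)C(=C)CCC1=C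
F6 | step 13 | lithium C1(C10) enolate of the 1-methyl ketone derived from F5 | [Li+].[O-]C=1C[C@@](C)(O[Si](CC)(CC)CC)C[C@H](O[Si](C)(C)C(C)(C)C)C(OC(C)=O)C(=C)CCC=1C
F7 | step 16 | (1S,5S,6S,8S)-6-(tert-butyldimethylsilyloxy)-1,8-dimethyl-4-oxo-8-(triethylsilyloxy)bicyclo[5.3.0]dec-9-en-10-yl trifluoromethanesulfonate | CC(C)(C)[Si](C)(C)O[C@H]2C[C@](C)(O[Si](CC)(CC)CC)C=C(OS(=O)(=O)C(F)(F)F)[C@@]3(C)CCC(=O)[C@H]23
F8 | step 17 | (1R,4S,5S,6S,8S)-6-(tert-butyldimethylsilyloxy)-1,8-dimethyl-4-(prop-1-en-2-yl)-8-(triethylsilyloxy)bicyclo[5.3.0]dec-9-en-4-ol | CC(C)(C)[Si](C)(C)O[C@H]2C[C@](C)(O[Si](CC)(CC)CC)C=C[C@@]3(C)CC[C@@](O)(C(C)=C)[C@H]23
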